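**Strategy.** Everything rests on breaking the C20–C17 bond of the cyclohexane (C20–C17–C16–C2–C18–C19), C20 being the spiro carbon that carries N4 and sits next to the carbinol C15 of the pyrrolidine. N4–C20–C15(O)–C14–C3 is then (S)-malic acid with C20 as a carboxyl carbon. A malimide-derived tertiary hydroxylactam bearing a ketal-masked 2-(silylmethyl)allyl chain on C20 is ionised to an N-acyliminium ion, and the allylsilane terminus adds to C20 anti to the C15 benzyloxy group. This single operation closes the cyclohexane, sets the quaternary spiro centre relative to C15 and leaves an exo-methylene (the future ester carbon on C16) beside the masked C2 ketone.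

Key step: step 6

Remark: atom labels are N1/C2/C7 (indoline N, C-2, C-3), C6–C5 (CH2CH2 from C7 to N4), C3–C14 (pyrrolidine CH2CH2), C15 (CHOH), C20 (spiro carbon), C17, C16 (CH–CO2Me), C18, C19 (cyclohexane); a SMILES with one unassigned centre denotes an epimer mixture whose extra centre is erased or reset later.

**Step 1**
Reactants: 1 (S)-malic acid; 2 4-methoxybenzylamine
Product: 3 (S)-3-hydroxy-1-(4-methoxybenzyl)pyrrolidine-2,5-dione
Conditions: p-xylene, reflux, Dean–Stark
Reagents that add atoms: none
Why: Thermal condensation of a 1,4-diacid with a primary amine gives the cyclic imide (imide formation), and since no base is present the carbinol centre of malic acid should be carried over unchanged (ee to be checked at 4).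

**Step 2**
Reactants: 3 (S)-3-hydroxy-1-(4-methoxybenzyl)pyrrolidine-2,5-dione
Product: 4 (S)-3-(benzyloxy)-1-(4-methoxybenzyl)pyrrolidine-2,5-dione
Conditions: BnBr, Ag2O, Et2O, rt, dark
Reagents that add atoms: benzyl bromide BrCc1ccccc1
Why: Silver(I) oxide-promoted O-benzylation (neutral Williamson-type etherification) avoids the β-elimination and racemisation that alkoxide bases would cause in an α-oxygenated imide.

**Step 3**
Reactants: 5 (2-bromoallyl)trimethylsilane; 6 3-bromopropanoyl chloride
Product: 8 5-bromo-2-[(trimethylsilyl)methyl]pent-1-en-3-one, via vinyl Grignard reagent 7 (not isolated)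
Conditions: Mg, THF, 40 °C; then added to 6, Fe(acac)3 (3 mol%), THF, −78 °C
Reagents that add atoms: none
Why: Iron-catalysed acylation of the vinyl Grignard reagent by the acid chloride at −78 °C (Grignard ketone synthesis, inverse addition) should stop at the ketone; the primary bromide is not attacked and the allylsilane, now conjugated to the carbonyl, is not nucleophilic.

**Step 4**
Reactants: 8 5-bromo-2-[(trimethylsilyl)methyl]pent-1-en-3-one
Product: 9 2-(2-bromoethyl)-2-[3-(trimethylsilyl)prop-1-en-2-yl]-1,3-dioxolane
Conditions: TMSOCH2CH2OTMS, TMSOTf (5 mol%), CH2Cl2, −78 → −20 °C; pyridine quench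
Reagents that add atoms: 1,2-bis(trimethylsilyloxy)ethane C[Si](C)(C)OCCO[Si](C)(C)C
Why: Noyori ketalisation is aprotic and cold, so the β-bromo ketone should not lose HBr and the allylsilane should not be protodesilylated while the enone carbonyl is converted into the dioxolane.

**Step 5**
Reactants: 9 2-(2-bromoethyl)-2-[3-(trimethylsilyl)prop-1-en-2-yl]-1,3-dioxolane; 4 (S)-3-(benzyloxy)-1-(4-methoxybenzyl)pyrrolidine-2,5-dione
Product: 11 (4S)-4-(benzyloxy)-5-hydroxy-1-(4-methoxybenzyl)-5-(2-{2-[3-(trimethylsilyl)prop-1-en-2-yl]-1,3-dioxolan-2-yl}ethyl)pyrrolidin-2-one (both C5 epimers), via Grignard reagent 10 (not isolated)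
Conditions: Mg, THF, 25 °C; then added to 4, CH2Cl2, −78 → −20 °C; H2O
Reagents that add atoms: none
Why: Grignard addition to the O-benzyl malimide should occur at the carbonyl next to the benzyloxy-bearing carbon (inductive activation and chelation) and stop at the magnesium alkoxide of the hemiaminal; the new hemiaminal centre is a mixture that step 6 erases.

**Step 6 (key step)**
Reactants: 11 tertiary hydroxylactam
Product: 13 (4S,5R)-4-(benzyloxy)-8,8-(ethylenedioxy)-1-(4-methoxybenzyl)-7-methylene-1-azaspiro[4.5]decan-2-one, via N-acyliminium ion 12 (not isolated)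
Conditions: BF3·OEt2 (3 equiv), CH2Cl2 (0.02 M), −78 → 0 °C
Reagents that add atoms: none
Why: BF3 ionises the tertiary hemiaminal of 11 to the planar N-acyliminium ion 12, so both C20 epimers converge; the CH2 terminus of the 2-substituted allylsilane then bonds to C20 (new C20–C17 bond) while the C–Si bond stabilises the developing β-cation, and loss of silicon leaves the exo-methylene. The closest known reaction is the N-acyliminium/allylsilane cyclisation (intramolecular Hosomi–Sakurai-type capture) used to make spiro-lactams from imide-derived tertiary hydroxylactams. The cyclohexane closes through a chair-like transition state, 6-exo with respect to the C=N+ bond and 6-endo with respect to the alkene. The one new stereocentre, C20, is controlled by the neighbouring C15 benzyloxy group (1,2-induction inside the lactam): the bulky, fully substituted nucleophile should enter on the face anti to the C–O bond, which puts C17 trans and the existing C19 arm cis to oxygen, as in the target. The step needs this facial selectivity and ionisation of the hemiaminal in preference to the dioxolane; the first rests on the benzyloxy group, which A(1,2) strain with the in-plane C19 arm tilts over one face of C20, the second on the far easier ionisation of the N,O-acetal at low temperature and high dilution. Proton loss to the enamide is reversible under these conditions and returns to 12.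

**Step 7**
Reactants: 13 spiro lactam
Product: 15 (4S,5R)-4-(benzyloxy)-8,8-(ethylenedioxy)-7-(hydroxymethyl)-1-(4-methoxybenzyl)-1-azaspiro[4.5]decan-2-one (C7 epimers), via B-alkyl-9-BBN adduct 14 (not isolated)
Conditions: 9-BBN, THF, 0 °C → rt; then NaOH, H2O2, 0 °C
Reagents that add atoms: hydrogen peroxide OO
Why: Anti-Markovnikov Brown hydroboration–oxidation of the 1,1-disubstituted alkene should give the primary alcohol without reducing the lactam; the new CH centre (C16) is a mixture that disappears when C16 becomes part of the enol triflate in step 16.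

**Step 8**
Reactants: 15 primary alcohol
Product: 17 methyl (4S,5R)-4-(benzyloxy)-8,8-(ethylenedioxy)-1-(4-methoxybenzyl)-2-oxo-1-azaspiro[4.5]decane-7-carboxylate (C7 epimers), via carboxylic acid 16 (not isolated)
Conditions: TEMPO (20 mol%), PhI(OAc)2, MeCN/pH 7 buffer, rt; then TMSCHN2, MeOH/PhMe, 0 °C
Reagents that add atoms: water O; (trimethylsilyl)diazomethane C[Si](C)(C)C=[N+]=[N-]
Why: Oxoammonium oxidation in buffered aqueous acetonitrile takes the primary alcohol through the aldehyde hydrate to the acid under conditions that spare the dioxolane, and diazoalkane esterification then gives the methyl ester without acid.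

**Step 9**
Reactants: 17 lactam ester
Product: 18 methyl (4S,5R)-4-(benzyloxy)-8,8-(ethylenedioxy)-1-(4-methoxybenzyl)-1-azaspiro[4.5]decane-7-carboxylate (C7 epimers)
Conditions: [Ir(coe)2Cl]2 (1 mol%), Et2SiH2, CH2Cl2, rt
Reagents that add atoms: none
Why: Iridium-catalysed hydrosilylation of tertiary amides (deoxygenative amide reduction) should convert the lactam C=O into CH2 and leave the methyl ester, the ketal and the benzyl ether untouched.

**Step 10**
Reactants: 18 N-(4-methoxybenzyl) amine
Product: 20 methyl (4S,5R)-4-(benzyloxy)-8,8-(ethylenedioxy)-1-azaspiro[4.5]decane-7-carboxylate (C7 epimers), via 1-chloroethyl carbamate 19 (not isolated)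
Conditions: ClCO2CHClCH3, K2CO3 (solid), ClCH2CH2Cl, reflux; then MeOH, 50 °C; aq NaHCO3
Reagents that add atoms: none
Why: Chloroformate N-dealkylation (von Braun-type) acylates the tertiary amine, expels the 4-methoxybenzyl group as its chloride and, on methanolysis of the 1-chloroethyl carbamate, should release the secondary amine while the O-benzyl ether stays.

**Step 11**
Reactants: 21 methyl 2-(2-nitrophenyl)acetate; 22 allyl bromide
Product: 23 methyl 2-(2-nitrophenyl)pent-4-enoate (racemic)
Conditions: K2CO3, DMF, 0 °C → rt
Reagents that add atoms: none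
Why: The nitro-stabilised aryl-acetate anion is C-alkylated once by allyl bromide (enolate alkylation), a second alkylation being slow for the hindered tertiary carbanion.

**Step 12**
Reactants: 23 methyl 2-(2-nitrophenyl)pent-4-enoate
Product: 25 methyl 2-(2-nitrophenyl)-4-oxobutanoate, via ozonide 24 (not isolated)
Conditions: O3, CH2Cl2, −78 °C; then Me2S, → rt
Reagents that add atoms: ozone O=[O+][O-]
Why: Ozonolysis with reductive work-up cleaves the terminal alkene to the aldehyde; nitroarene and ester are inert to ozone.

**Step 13**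
Reactants: 20 secondary amine; 25 methyl 2-(2-nitrophenyl)-4-oxobutanoate
Product: 26 N-[4-methoxy-3-(2-nitrophenyl)-4-oxobutyl] derivative of 20 (epimers at C7 and C16)
Conditions: NaBH(OAc)3, AcOH, ClCH2CH2Cl, rt
Reagents that add atoms: none
Why: Reductive amination with triacetoxyborohydride should join the hindered secondary amine to the unhindered aldehyde through the iminium ion without reducing esters or the nitro group; C7 remains an epimer mixture because it is deprotonated in step 17.

**Step 14**
Reactants: 26 nitroarene
Product: 28 methyl N-aryl carbamate corresponding to 26 (NO2 replaced by NHCO2Me), via aniline 27 (not isolated)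
Conditions: H2 (1 atm), Pt/C (sulfided), EtOAc, rt; filter; then ClCO2Me, aq NaHCO3, 0 °C
Reagents that add atoms: methyl chloroformate COC(=O)Cl
Why: Sulfided platinum hydrogenates the nitro group without hydrogenolysis of the benzyl ether, and immediate Schotten–Baumann acylation should trap the aniline as its carbamate before it can lactamise onto the neighbouring ester.

**Step 15**
Reactants: 28 ketal carbamate
Product: 29 β-keto ester (C2 ketone, C16 CO2Me; keto/enol and epimer mixture)
Conditions: 1 M HCl, THF, rt
Reagents that add atoms: water O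
Why: Acetal hydrolysis unmasks the C2 ketone; carbamate, methyl esters and benzyl ether are stable to dilute acid and the protonated amine is inert.

**Step 16**
Reactants: 29 β-keto ester
Product: 30 enol triflate (C16=C2 alkene, C2–OTf, C16–CO2Me)
Conditions: NaH (1.05 equiv), THF, 0 °C; then PhNTf2, 0 °C → rt
Reagents that add atoms: N-phenylbis(trifluoromethanesulfonimide) O=S(=O)(N(c1ccccc1)S(=O)(=O)C(F)(F)F)C(F)(F)F
Why: One equivalent of base deprotonates only the β-keto ester, by far the most acidic site, and O-sulfonylation of the enolate (enol triflate formation) makes C2 the electrophilic β-carbon of an enoate.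

**Step 17**
Reactants: 30 enol triflate
Product: 32 15-O-benzyl ether of the target, via ene-carbamate macrocycle 31 (not isolated)
Conditions: Cs2CO3, DMF (3 mM), 50 °C; then KHMDS, THF, −40 → 0 °C; AcOH
Reagents that add atoms: none
Why: Proposed new method: the carbamate anion should add to C2 and expel triflate (vinylogous substitution), closing an eleven-membered ring through N1 in which C2 stays sp2, so no bridgehead alkene is needed; KHMDS then forms the C7 aryl-acetate enolate, which adds 5-exo-trig to C2 on the only face its C6–C5–N4 tether can reach (C7 cis to N4, N1 cis to C15), with the C7 ester expected to turn away from the developing C16 ester enolate (over C18) and C16 protonated on the N1 face so that its ester lies pseudo-equatorial on the boat cyclohexane; the closest known reactions are addition–elimination of nitrogen nucleophiles to enol triflates of β-keto esters and intramolecular Michael additions of ester enolates to N-acyl vinylogous carbamates.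

**Step 18**
Reactants: 32 15-O-benzyl ether of the target
Product: 33 target compound
Conditions: H2 (1 atm), Pd(OH)2/C, MeOH/AcOH, rt
Reagents that add atoms: none
Why: Palladium-catalysed hydrogenolysis removes the O-benzyl group (acetic acid keeps N4 protonated so it does not poison the catalyst) without touching carbamate, esters or any stereocentre.

**Compound list**

1 | (S)-malic acid | C([C@@H](C(=O)O)O)C(=O)O | starting material
2 | 4-methoxybenzylamine | COc1ccc(CN)cc1 | starting material
3 | (S)-3-hydroxy-1-(4-methoxybenzyl)pyrrolidine-2,5-dione | O[C@H]1CC(=O)N(Cc2ccc(OC)cc2)C1=O | intermediate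
4 | (S)-3-(benzyloxy)-1-(4-methoxybenzyl)pyrrolidine-2,5-dione | O=C1C[C@H](OCc2ccccc2)C(=O)N1Cc1ccc(OC)cc1 | intermediate
5 | (2-bromoallyl)trimethylsilane | C=C(Br)C[Si](C)(C)C | starting material
6 | 3-bromopropanoyl chloride | O=C(Cl)CCBr | starting material
7 | [1-(trimethylsilylmethyl)vinyl]magnesium bromide | C=C([Mg]Br)C[Si](C)(C)C | intermediate (not isolated)
8 | 5-bromo-2-[(trimethylsilyl)methyl]pent-1-en-3-one | C=C(C[Si](C)(C)C)C(=O)CCBr | intermediate
9 | 2-(2-bromoethyl)-2-[3-(trimethylsilyl)prop-1-en-2-yl]-1,3-dioxolane | C=C(C[Si](C)(C)C)C1(CCBr)OCCO1 | intermediate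
10 | Grignard reagent of 9 | C=C(C[Si](C)(C)C)C1(CC[Mg]Br)OCCO1 | intermediate (not isolated)
11 | (4S)-4-(benzyloxy)-5-hydroxy-1-(4-methoxybenzyl)-5-(2-{2-[3-(trimethylsilyl)prop-1-en-2-yl]-1,3-dioxolan-2-yl}ethyl)pyrrolidin-2-one, C5 epimers | C=C(C[Si](C)(C)C)C1(OCCO1)CCC1(O)N(Cc2ccc(OC)cc2)C(=O)C[C@@H]1OCc1ccccc1 | intermediate
12 | N-acyliminium ion from 11 | C=C(C[Si](C)(C)C)C1(OCCO1)CCC1=[N+](Cc2ccc(OC)cc2)C(=O)C[C@@H]1OCc1ccccc1 | intermediate (not isolated)
13 | (4S,5R)-4-(benzyloxy)-8,8-(ethylenedioxy)-1-(4-methoxybenzyl)-7-methylene-1-azaspiro[4.5]decan-2-one | C=C1C[C@]2(N(Cc3ccc(OC)cc3)C(=O)C[C@@H]2OCc2ccccc2)CCC14OCCO4 | intermediate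
14 | B-alkyl-9-BBN adduct of 13 (boron on the former methylene carbon) | C1CCC2CCCC1B2CC1C[C@]2(N(Cc3ccc(OC)cc3)C(=O)C[C@@H]2OCc2ccccc2)CCC14OCCO4 | intermediate (not isolated)
15 | 7-(hydroxymethyl) spiro lactam, C7 epimers | OCC1C[C@]2(N(Cc3ccc(OC)cc3)C(=O)C[C@@H]2OCc2ccccc2)CCC14OCCO4 | intermediate
16 | spiro lactam 7-carboxylic acid, C7 epimers | OC(=O)C1C[C@]2(N(Cc3ccc(OC)cc3)C(=O)C[C@@H]2OCc2ccccc2)CCC14OCCO4 | intermediate (not isolated)
17 | methyl (4S,5R)-4-(benzyloxy)-8,8-(ethylenedioxy)-1-(4-methoxybenzyl)-2-oxo-1-azaspiro[4.5]decane-7-carboxylate, C7 epimers | COC(=O)C1C[C@]2(N(Cc3ccc(OC)cc3)C(=O)C[C@@H]2OCc2ccccc2)CCC14OCCO4 | intermediate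
18 | methyl (4S,5R)-4-(benzyloxy)-8,8-(ethylenedioxy)-1-(4-methoxybenzyl)-1-azaspiro[4.5]decane-7-carboxylate, C7 epimers | COC(=O)C1C[C@]2(N(Cc3ccc(OC)cc3)CC[C@@H]2OCc2ccccc2)CCC14OCCO4 | intermediate
19 | N-(1-chloroethoxycarbonyl) analogue of 18 (PMB replaced) | COC(=O)C1C[C@]2(N(C(=O)OC(C)Cl)CC[C@@H]2OCc2ccccc2)CCC14OCCO4 | intermediate (not isolated)
20 | methyl (4S,5R)-4-(benzyloxy)-8,8-(ethylenedioxy)-1-azaspiro[4.5]decane-7-carboxylate, C7 epimers | COC(=O)C1C[C@]2(NCC[C@@H]2OCc2ccccc2)CCC14OCCO4 | intermediate
21 | methyl 2-(2-nitrophenyl)acetate | COC(=O)Cc1ccccc1[N+](=O)[O-] | starting material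
22 | allyl bromide | C=CCBr | starting material
23 | methyl 2-(2-nitrophenyl)pent-4-enoate (racemic) | COC(=O)C(CC=C)c1ccccc1[N+](=O)[O-] | intermediate
24 | ozonide (1,2,4-trioxolane) of 23 | COC(=O)C(CC1OCOO1)c1ccccc1[N+](=O)[O-] | intermediate (not isolated)
25 | methyl 2-(2-nitrophenyl)-4-oxobutanoate (racemic) | COC(=O)C(CC=O)c1ccccc1[N+](=O)[O-] | intermediate
26 | N-[4-methoxy-3-(2-nitrophenyl)-4-oxobutyl] derivative of 20 | COC(=O)C1C[C@]2(N(CCC(C(=O)OC)c3ccccc3[N+](=O)[O-])CC[C@@H]2OCc2ccccc2)CCC14OCCO4 | intermediate
27 | aniline from 26 | COC(=O)C1C[C@]2(N(CCC(C(=O)OC)c3ccccc3N)CC[C@@H]2OCc2ccccc2)CCC14OCCO4 | intermediate (not isolated)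
28 | methyl N-aryl carbamate from 27 | COC(=O)C1C[C@]2(N(CCC(C(=O)OC)c3ccccc3NC(=O)OC)CC[C@@H]2OCc2ccccc2)CCC14OCCO4 | intermediate
29 | β-keto ester (ketal of 28 removed) | COC(=O)C1C[C@]2(N(CCC(C(=O)OC)c3ccccc3NC(=O)OC)CC[C@@H]2OCc2ccccc2)CCC1=O | intermediate
30 | enol triflate of 29 | COC(=O)C=1C[C@]2(N(CCC(C(=O)OC)c3ccccc3NC(=O)OC)CC[C@@H]2OCc2ccccc2)CCC=1OS(=O)(=O)C(F)(F)F | intermediate
31 | eleven-membered ene-carbamate (N1 bonded to C2; C7 epimers) | COC(=O)C=1C[C@]2(N3CC[C@@H]2OCc2ccccc2)CCC=1N(C(=O)OC)c1ccccc1C(C(=O)OC)CC3 | intermediate (not isolated)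
32 | 15-O-benzyl ether of the target (C2 R, C7 S, C16 R, C20 R, C15 S) | COC(=O)[C@@H]1C[C@@]23CC[C@@]14N(C(=O)OC)c1ccccc1[C@@]4(C(=O)OC)CCN2CC[C@@H]3OCc1ccccc1 | intermediate
33 | target, CNP0144467.1 | COC(=O)[C@@H]1C[C@@]23CC[C@@]14N(C(=O)OC)c1ccccc1[C@@]4(C(=O)OC)CCN2CC[C@@H]3O | target

**Step count.** Total: 18 steps. Longest linear sequence: 14 steps (1, 2, 5–10, 13–18).

**Steps most likely to fail**

1. Step 17 (proposed new method). The triflate may be lost by attack at sulfur or hydrolysis. The eleven-membered N1–C2 closure may be outrun by oligomerisation. The C7 enolate may acylate the carbamate carbonyl instead of adding to C2. Facial control at C7 may be poor. The reverse order (C7 first) is not relied on, because its adduct could lose triflate only by forming a bridgehead alkene. Fallback with known reactions, made one bond at a time: setting out from 30, palladium-catalysed amidation of the enol triflate by the tethered carbamate (Pd2(dba)3, Xantphos, Cs2CO3, dioxane, high dilution) would give the ene-carbamate macrocycle 31 as an isolated compound. Soft enolisation (TBSOTf, Et3N) would convert its C7 ester into the silyl ketene acetal F1. A Lewis-acid Mukaiyama–Michael addition (TMSOTf or TiCl4, CH2Cl2, −78 °C), in which acylation of the carbamate is not possible, would close C2–C7 and come back to the route at 32.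

2. Step 6. The allylsilane may attack the face syn to the benzyloxy group and give the C20 epimer. Proton loss to the enamide or protodesilylation may also precede ring closure. Fallback that replaces steric shielding by anchimeric assistance: setting out from 3, pivaloylation (PivCl, pyridine) would give the pivalate imide F2. Addition of Grignard reagent 10 at −78 °C would give the hydroxylactam pivalate F3. Ionisation with BF3·OEt2 would then pass through a cis-fused acyloxonium ion that can only be opened anti to oxygen, giving the spiro lactam pivalate F4. Methanolysis (NaOMe, MeOH) to the spiro lactam alcohol F5 and benzylation (NaH, BnBr, Bu4NI) would come back to the route at 13.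

3. Step 10. Acylation of the hindered, α-tertiary amine may stall, and the dioxolane may be exchanged or lost during the hot methanolysis. Fallback that removes the group oxidatively one stage earlier: setting out from 17, ceric ammonium nitrate (MeCN/H2O, 0 °C) would cleave the N-(4-methoxybenzyl) group of the lactam to give the N–H lactam F6. Iridium-catalysed hydrosilylation of this secondary amide (Et2SiH2) would give the secondary amine and come back to the route at 20.

**Further compounds**

F1 | step 17 | tert-butyldimethylsilyl ketene acetal of the C7 ester of 31 | COC(=O)C=1C[C@]2(N3CC[C@@H]2OCc2ccccc2)CCC=1N(C(=O)OC)c1ccccc1C(=C(OC)O[Si](C)(C)C(C)(C)C)CC3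
F2 | step 6 | (S)-1-(4-methoxybenzyl)-2,5-dioxopyrrolidin-3-yl pivalate | CC(C)(C)C(=O)O[C@H]1CC(=O)N(Cc2ccc(OC)cc2)C1=O
F3 | step 6 | pivalate analogue of hydroxylactam 11 (C5 epimers) | C=C(C[Si](C)(C)C)C1(OCCO1)CCC1(O)N(Cc2ccc(OC)cc2)C(=O)C[C@@H]1OC(=O)C(C)(C)C
F4 | step 6 | pivalate analogue of spiro lactam 13 | C=C1C[C@]2(N(Cc3ccc(OC)cc3)C(=O)C[C@@H]2OC(=O)C(C)(C)C)CCC14OCCO4
F5 | step 6 | (4S,5R)-8,8-(ethylenedioxy)-4-hydroxy-1-(4-methoxybenzyl)-7-methylene-1-azaspiro[4.5]decan-2-one | C=C1C[C@]2(N(Cc3ccc(OC)cc3)C(=O)C[C@@H]2O)CCC14OCCO4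
F6 | step 10 | methyl (4S,5R)-4-(benzyloxy)-8,8-(ethylenedioxy)-2-oxo-1-azaspiro[4.5]decane-7-carboxylate (N–H lactam, C7 epimers) | COC(=O)C1C[C@]2(NC(=O)C[C@@H]2OCc2ccccc2)CCC14OCCO4
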